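- Per second is the unit in which I compare two clocks on second intermediate in four set-ups: partner releases it, and open intermediate captures it.

| setting | Friday's | Tuesday's | Saturday's | Wednesday's |
|---|---|---|---|---|
| starting material | 20 mM | 20 mM | 20 mM | 20 mM (fed, over 8.00 min) |
| partner | 22.0 mM (fed, over 8.00 min) | 22.0 mM | 22.0 mM | 22.0 mM |
| time | 10 min |  | 10 min | 10 min |
| remark | all but partner at the start; partner goes in evenly over 8.00 min, the run ends at 10 min | a single well-mixed tank run continuously and read at steady state, 10 min in it on average | everything together in a closed stirred flask, run for 10 min | a stirred flask in which starting material is dosed at a steady rate over 8.00 min without added volume, worked up at 10 min |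

    partner + target → over-reaction product (k1 = 0.0711 M⁻¹ s⁻¹)
    2 open intermediate → homo product (k2 = 0.0131 M⁻¹ s⁻¹)
    starting material ⇌ dormant form (K3 = 0.210, k3 = 8.22 × 10⁻⁴ s⁻¹)
    partner → second intermediate (k4 = 0.00132 s⁻¹)
    starting material ⇌ open intermediate (K5 = 3.39, k5 = 0.00245 s⁻¹)
    open intermediate + second intermediate → target (k6 = 0.320 M⁻¹ s⁻¹)

- a species is counted by the starting material in it: one homo product counts as two
- two of one species on the left: rate k times its square, two consumed each time
- the stated concentrations are those of everything mixed, before any reaction; amounts are the same in each set-up
- the feed brings no volume worth counting
- run time (Friday's): 10 min

- the set-up with the highest amount of target at the outlet or at the end, in percent of the starting material put in ("none" if the first two lie within 2 percentage points) (Friday's / Tuesday's / Saturday's / Wednesday's / none)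
- amount of target at the outlet or at the end, in percent of the starting material put in, Friday's
- amount of target at the outlet or at the end, in percent of the starting material put in, Tuesday's
- amount of target at the outlet or at the end, in percent of the starting material put in, Saturday's
- amount of target at the outlet or at the end, in percent of the starting material put in, Wednesday's

- Release runs at 0.00132 s⁻¹, while capture is pseudo-first-order, with a constant of 0.320 M⁻¹ s⁻¹ times the open intermediate present.
- The crossing level is 20.6%: the fraction of the starting-material charge standing as open intermediate at which capture matches release. Above it, capture's constant exceeds release's.
- For Saturday's, my first ceiling takes capture as instant, so target stays under the partner released in 10 min, which is 60.2% of the starting-material charge.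
- In Saturday's, open intermediate stays under its equilibrium share of 73.7%, so capture stays under 0.283 min⁻¹. Two steps in series then lower the ceiling to 43.3%.
- For my floor, Saturday's open intermediate reaches the crossing level in about 1.40 min at its starting forward rate, so I hold it there throughout, ignoring that lag. Equal constants in series give 20.7%.
- Target has a half-life of 7.4 min by over-reaction alone, with partner as charged. Charging target a third of the run at that rate leaves a floor of 15.2% for Saturday's.
- Friday's partner spends 6.00 min in the flask on average, so its first ceiling is 41.6%, lower than Saturday's.
- The forecast names Saturday's, on the ground that “having everything present from time zero wins”. It gives 17.5% for Friday's, 15% for Tuesday's, 24% for Saturday's and 20% for Wednesday's. Its Saturday's figure lies inside my bracket.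
- The simulation gives Saturday's as best, with 14.1% for Friday's, 15.3% for Tuesday's, 23.8% for Saturday's and 17.0% for Wednesday's. Saturday's also lies inside the bracket.
- Saturday's has not come to rest at 10.0 min: open intermediate reads 32.2%, above the crossing level, and 42% of the partner charge remains. Friday's, left until 40 min, shows open intermediate at 10.4%, under the crossing level, with target at 55.2%. Saturday's crosses too: at 100 min, open intermediate reads 3.62% and partner 0%. Target has risen from 23.8% to 69.6%, and over-reaction product from 4.73% to 18.3%.

All constants belong to no real substance, and the outcome is calculated.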